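**Plan**
- Retrosynthesis: the six O–Si bonds are cut first; then the C-1–C-8a ring bond (with H-2 returned to C-8a), which opens the carbocyclic ring to an (E,E)-2,3-bis(arylidene)-1,4-diarylbutane-1,4-dione; then the central C-2–C-3 diene bond; then the two arylidene C=C bonds, back to two aldehydes and one common α-bromo acyl ylide.
- Forward: ylide, two (Z)-α-bromochalcones (Wittig), stannylation of one, Stille coupling to join the chain, light-driven closure of the cyclohexadiene ring (ring B) onto the 3-methoxy-4,5-disiloxyphenyl ring (ring A), then desilylation.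
- Enabling feature: in the open diene, the ring A bond C-4a=C-8a, C-3=C-4 and C-2=C-1 form a helically twisted cis-hexatriene whose ends (the arene carbon ortho to the side chain and the benzylidene carbon C-1) lie face to face. The two aroyl C=O groups on C-2 and C-3 are 1,4-related and can hold one metal in a seven-membered chelate.
- Stereochemistry: the cis H-1/H-2 relation comes from the E,E geometry through conrotatory 6π photocyclisation and a suprafacial [1,5]-H shift from C-8a to C-2. The absolute sense comes from a chiral Sc(OTf)3–PyBox chelate that selects one helix of the diene.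
- Helpers: tert-butyldimethylsilyl (TBS) ethers protect the phenols and steer closure to the carbon next to OMe; the chelate ring is lost on work-up and the silyl groups in the last step.

Key step: step 13

Remark: TBS = tert-butyldimethylsilyl (TBSO = its ether); locants C-1 to C-8a are those of the 1,2-dihydronaphthalene core of the target.
Assumption: which helix of the diene the chelate of a given ligand enantiomer prefers cannot be derived with certainty; the ligand is used as the enantiomer that delivers the drawn configuration.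

Step 1
Reactants: 1 2-bromo-1-(4-hydroxyphenyl)ethan-1-one
Product: 2 [2-(4-hydroxyphenyl)-2-oxoethyl]triphenylphosphonium bromide
Conditions: PPh3, THF, 20 °C
Reagents that add atoms: triphenylphosphine c1ccc(cc1)P(c1ccccc1)c1ccccc1
Why: SN2 alkylation of the phosphine by the phenacyl bromide (phosphonium salt formation) should be fast, and the free phenol is inert.

Step 2
Reactants: 2 [2-(4-hydroxyphenyl)-2-oxoethyl]triphenylphosphonium bromide
Product: 3 1-[4-(TBSO)phenyl]-2-(triphenyl-λ5-phosphanylidene)ethan-1-one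
Conditions: TBSCl, Et3N, CH2Cl2, 0 to 20 °C; aqueous NaHCO3 work-up
Reagents that add atoms: tert-butyldimethylsilyl chloride CC(C)(C)[Si](C)(C)Cl
Why: Et3N removes the acidic P–CH2 proton (acyl-stabilised ylide formation) and the phenolic proton, the phenoxide is silylated, and any O-silylated ylide should revert on aqueous work-up.

Step 3
Reactants: 3 1-[4-(TBSO)phenyl]-2-(triphenyl-λ5-phosphanylidene)ethan-1-one
Product: 4 2-bromo-1-[4-(TBSO)phenyl]-2-(triphenyl-λ5-phosphanylidene)ethan-1-one
Conditions: N-bromosuccinimide, CH2Cl2, −20 to 20 °C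
Reagents that add atoms: N-bromosuccinimide O=C1CCC(=O)N1Br
Why: Electrophilic bromination of the nucleophilic ylide carbon followed by proton transfer to the succinimide anion (halogenation of a stabilised phosphorane) should give the isolable α-bromo ylide.

Step 4
Reactants: 5 3,4-dihydroxy-5-methoxybenzaldehyde
Product: 6 3,4-bis(TBSO)-5-methoxybenzaldehyde
Conditions: TBSCl, imidazole, DMF, 20 °C
Reagents that add atoms: tert-butyldimethylsilyl chloride CC(C)(C)[Si](C)(C)Cl
Why: Imidazole-promoted silylation of both phenols (silyl ether formation) leaves the aldehyde untouched.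

Step 5
Reactants: 6 3,4-bis(TBSO)-5-methoxybenzaldehyde; 4 2-bromo-1-[4-(TBSO)phenyl]-2-(triphenyl-λ5-phosphanylidene)ethan-1-one
Product: 7 (Z)-2-bromo-3-[3,4-bis(TBSO)-5-methoxyphenyl]-1-[4-(TBSO)phenyl]prop-2-en-1-one
Conditions: toluene, 90 °C, exclusion of light
Reagents that add atoms: none
Why: Wittig olefination with a carbonyl-stabilised α-bromo ylide is reversible up to the oxaphosphetane and should place the aryl group trans to the aroyl group, which is the (Z)-bromoalkene.

Step 6
Reactants: 7 (Z)-2-bromo-3-[3,4-bis(TBSO)-5-methoxyphenyl]-1-[4-(TBSO)phenyl]prop-2-en-1-one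
Product: 8 (Z)-3-[3,4-bis(TBSO)-5-methoxyphenyl]-1-[4-(TBSO)phenyl]-2-(trimethylstannyl)prop-2-en-1-one
Conditions: Me3SnSnMe3, Pd(PPh3)4 (5 mol%), toluene, 90 °C
Reagents that add atoms: hexamethylditin C[Sn](C)(C)[Sn](C)(C)C
Why: Palladium-catalysed stannylation of a vinyl bromide with a distannane (oxidative addition, Sn–Sn transmetalation, reductive elimination) should retain the alkene geometry.

Step 7
Reactants: 9 2,3,4-trihydroxybenzaldehyde
Product: 10 4-hydroxy-2,2-diphenyl-1,3-benzodioxole-5-carbaldehyde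
Conditions: Ph2CCl2, diphenyl ether, 175 °C
Reagents that add atoms: dichlorodiphenylmethane ClC(Cl)(c1ccccc1)c1ccccc1
Why: Catechol ketalisation should bridge O-3 and O-4, because the more acidic 4-hydroxyl reacts first and closes onto O-3 while the 2-hydroxyl is held by a hydrogen bond to the aldehyde.

Step 8
Reactants: 10 4-hydroxy-2,2-diphenyl-1,3-benzodioxole-5-carbaldehyde
Product: 11 4-methoxy-2,2-diphenyl-1,3-benzodioxole-5-carbaldehyde
Conditions: MeI, K2CO3, DMF, 40 °C
Reagents that add atoms: iodomethane CI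
Why: Williamson etherification of the remaining chelated phenol should be clean because the cyclic ketal cannot migrate to the free oxygen.

Step 9
Reactants: 11 4-methoxy-2,2-diphenyl-1,3-benzodioxole-5-carbaldehyde
Product: 12 3,4-dihydroxy-2-methoxybenzaldehyde
Conditions: AcOH/H2O 4:1, reflux
Reagents that add atoms: none
Why: Acid hydrolysis of the diphenylmethylene ketal releases benzophenone and frees the catechol without touching the methyl ether or the aldehyde.

Step 10
Reactants: 12 3,4-dihydroxy-2-methoxybenzaldehyde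
Product: 13 3,4-bis(TBSO)-2-methoxybenzaldehyde
Conditions: TBSCl, imidazole, DMF, 20 °C
Reagents that add atoms: tert-butyldimethylsilyl chloride CC(C)(C)[Si](C)(C)Cl
Why: Imidazole-promoted silylation of both phenols (silyl ether formation), with no free neighbouring oxygen left to which a silyl group could migrate.

Step 11
Reactants: 13 3,4-bis(TBSO)-2-methoxybenzaldehyde; 4 2-bromo-1-[4-(TBSO)phenyl]-2-(triphenyl-λ5-phosphanylidene)ethan-1-one
Product: 14 (Z)-2-bromo-3-[3,4-bis(TBSO)-2-methoxyphenyl]-1-[4-(TBSO)phenyl]prop-2-en-1-one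
Conditions: toluene, 100 °C, exclusion of light
Reagents that add atoms: none
Why: Wittig olefination with the stabilised α-bromo ylide should again place the aryl group trans to the aroyl group, giving the (Z)-bromoalkene.

Step 12
Reactants: 8 (Z)-3-[3,4-bis(TBSO)-5-methoxyphenyl]-1-[4-(TBSO)phenyl]-2-(trimethylstannyl)prop-2-en-1-one; 14 (Z)-2-bromo-3-[3,4-bis(TBSO)-2-methoxyphenyl]-1-[4-(TBSO)phenyl]prop-2-en-1-one
Product: 15 (2E,3E)-2-[3,4-bis(TBSO)-2-methoxybenzylidene]-3-[3,4-bis(TBSO)-5-methoxybenzylidene]-1,4-bis[4-(TBSO)phenyl]butane-1,4-dione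
Conditions: Pd2(dba)3 (5 mol%), AsPh3 (20 mol%), CuI (20 mol%), NMP, 50 °C, exclusion of light
Reagents that add atoms: none
Why: Copper-assisted Stille coupling of a vinylstannane with a vinyl bromide retains the geometry of both partners, so the (E,E)-diene with both aryl groups pointing inward should result.

Step 13
Reactants: 15 (2E,3E)-2-[3,4-bis(TBSO)-2-methoxybenzylidene]-3-[3,4-bis(TBSO)-5-methoxybenzylidene]-1,4-bis[4-(TBSO)phenyl]butane-1,4-dione
Product: 17 (1R,2R)-1-[3,4-bis(TBSO)-2-methoxyphenyl]-6,7-bis(TBSO)-8-methoxy-2,3-bis[4-(TBSO)benzoyl]-1,2-dihydronaphthalene, via the 1,8a-dihydronaphthalene 16 (not isolated)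
Conditions: Sc(OTf)3 (0.3 equiv), tBu-PyBox [2,6-bis(4-tert-butyl-4,5-dihydro-1,3-oxazol-2-yl)pyridine] (0.36 equiv, enantiomer as required for (1R,2R)-17), 4 Å molecular sieves, CH2Cl2, 427 nm LED, −20 °C, argon; then dark, 20 °C; pH 7 buffer work-up
Reagents that add atoms: none
Why: Proposed new method: chelation of the 1,4-related aroyl carbonyl groups on C-2 and C-3 by the chiral Sc(OTf)3–PyBox complex (a temporary seven-membered ring) is expected to hold one helix of the twisted s-cis diene and to shift its absorption into the violet so that only bound 15 is excited, whereupon conrotatory 6π electrocyclisation of the hexatriene C-8a=C-4a/C-4=C-3/C-2=C-1 gives the dearomatised 16 and a thermal suprafacial [1,5]-H shift from C-8a to C-2, driven by rearomatisation, gives 17. The closest known reaction types are the photocyclisation and [1,5]-H shift of (E,E)-bis(benzylidene)succinic anhydrides, imides and chirally bridged amide esters to cis-1-aryl-1,2-dihydronaphthalenes, and chiral Lewis acid controlled photoreactions of chelating enones that are excited selectively at long wavelength. Ring B closes in a 6π electrocyclic (6-endo type) mode in which all six ring carbons are the triene carbons. C-1 is set by the sense of conrotation, which the selected helix dictates (bonding on the Si face of C-1), and C-2 is set by delivery of H-8a on the face it already occupies; because both aryl groups of the E,E-diene point inward, H-1 and H-8a, and hence H-1 and H-2, end up cis. The step needs closure of ring A and not of the pendant ring, which is favoured because the closing carbon of ring A is ortho to OMe and para to a siloxy group (both oxygens meta to the side chain, the pattern that makes aryl trienes of this type close well) whereas the pendant ring offers one free ortho carbon activated by a single para oxygen; it needs closure next to OMe and not next to OTBS, which the bulk of the 5-siloxy group, pushed toward C-6 by the neighbouring 4-siloxy group, should secure; and it needs the E,E geometry to last until closure, which the rigid chelate and long-wavelength excitation should help. No base is present at any point, so the kinetically formed cis ketone should not epimerise.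

Step 14
Reactants: 17 (1R,2R)-1-[3,4-bis(TBSO)-2-methoxyphenyl]-6,7-bis(TBSO)-8-methoxy-2,3-bis[4-(TBSO)benzoyl]-1,2-dihydronaphthalene
Product: 18 (1R,2R)-1-(3,4-dihydroxy-2-methoxyphenyl)-6,7-dihydroxy-8-methoxy-2,3-bis(4-hydroxybenzoyl)-1,2-dihydronaphthalene
Conditions: HF·pyridine, pyridine/THF, 0 to 20 °C, argon; degassed work-up
Reagents that add atoms: none
Why: Fluoride cleaves the six aryl Si–O bonds (desilylation driven by the Si–F bond) in a pyridine-buffered, weakly acidic medium in which the C-2 centre next to the ketone should not epimerise and, under argon, the catechols should not be oxidised.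

**Compound list**
1 | 2-bromo-1-(4-hydroxyphenyl)ethan-1-one | O=C(CBr)c1ccc(O)cc1 | starting material
2 | [2-(4-hydroxyphenyl)-2-oxoethyl]triphenylphosphonium bromide | O=C(C[P+](c1ccccc1)(c1ccccc1)c1ccccc1)c1ccc(O)cc1.[Br-] | intermediate
3 | 1-[4-(TBSO)phenyl]-2-(triphenyl-λ5-phosphanylidene)ethan-1-one | O=C(C=P(c1ccccc1)(c1ccccc1)c1ccccc1)c1ccc(O[Si](C)(C)C(C)(C)C)cc1 | intermediate
4 | 2-bromo-1-[4-(TBSO)phenyl]-2-(triphenyl-λ5-phosphanylidene)ethan-1-one | O=C(C(Br)=P(c1ccccc1)(c1ccccc1)c1ccccc1)c1ccc(O[Si](C)(C)C(C)(C)C)cc1 | intermediate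
5 | 3,4-dihydroxy-5-methoxybenzaldehyde | COc1cc(C=O)cc(O)c1O | starting material
6 | 3,4-bis(TBSO)-5-methoxybenzaldehyde | COc1cc(C=O)cc(O[Si](C)(C)C(C)(C)C)c1O[Si](C)(C)C(C)(C)C | intermediate
7 | (Z)-2-bromo-3-[3,4-bis(TBSO)-5-methoxyphenyl]-1-[4-(TBSO)phenyl]prop-2-en-1-one | O=C(c1ccc(O[Si](C)(C)C(C)(C)C)cc1)/C(Br)=C/c1cc(OC)c(O[Si](C)(C)C(C)(C)C)c(O[Si](C)(C)C(C)(C)C)c1 | intermediate
8 | (Z)-3-[3,4-bis(TBSO)-5-methoxyphenyl]-1-[4-(TBSO)phenyl]-2-(trimethylstannyl)prop-2-en-1-one | O=C(c1ccc(O[Si](C)(C)C(C)(C)C)cc1)/C(=C/c1cc(OC)c(O[Si](C)(C)C(C)(C)C)c(O[Si](C)(C)C(C)(C)C)c1)[Sn](C)(C)C | intermediate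
9 | 2,3,4-trihydroxybenzaldehyde | O=Cc1ccc(O)c(O)c1O | starting material
10 | 4-hydroxy-2,2-diphenyl-1,3-benzodioxole-5-carbaldehyde | O=Cc1ccc2OC(c3ccccc3)(c3ccccc3)Oc2c1O | intermediate
11 | 4-methoxy-2,2-diphenyl-1,3-benzodioxole-5-carbaldehyde | COc1c(C=O)ccc2OC(c3ccccc3)(c3ccccc3)Oc12 | intermediate
12 | 3,4-dihydroxy-2-methoxybenzaldehyde | COc1c(C=O)ccc(O)c1O | intermediate
13 | 3,4-bis(TBSO)-2-methoxybenzaldehyde | COc1c(C=O)ccc(O[Si](C)(C)C(C)(C)C)c1O[Si](C)(C)C(C)(C)C | intermediate
14 | (Z)-2-bromo-3-[3,4-bis(TBSO)-2-methoxyphenyl]-1-[4-(TBSO)phenyl]prop-2-en-1-one | O=C(c1ccc(O[Si](C)(C)C(C)(C)C)cc1)/C(Br)=C/c1ccc(O[Si](C)(C)C(C)(C)C)c(O[Si](C)(C)C(C)(C)C)c1OC | intermediate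
15 | (2E,3E)-2-[3,4-bis(TBSO)-2-methoxybenzylidene]-3-[3,4-bis(TBSO)-5-methoxybenzylidene]-1,4-bis[4-(TBSO)phenyl]butane-1,4-dione | O=C(c1ccc(O[Si](C)(C)C(C)(C)C)cc1)/C(=C/c1ccc(O[Si](C)(C)C(C)(C)C)c(O[Si](C)(C)C(C)(C)C)c1OC)C(=C/c1cc(OC)c(O[Si](C)(C)C(C)(C)C)c(O[Si](C)(C)C(C)(C)C)c1)\C(=O)c1ccc(O[Si](C)(C)C(C)(C)C)cc1 | intermediate
16 | (1S,8aS)-1-[3,4-bis(TBSO)-2-methoxyphenyl]-6,7-bis(TBSO)-8-methoxy-2,3-bis[4-(TBSO)benzoyl]-1,8a-dihydronaphthalene (H-1 and H-8a cis) | COC1=C(O[Si](C)(C)C(C)(C)C)C(O[Si](C)(C)C(C)(C)C)=CC2=CC(C(=O)c3ccc(O[Si](C)(C)C(C)(C)C)cc3)=C(C(=O)c3ccc(O[Si](C)(C)C(C)(C)C)cc3)[C@H](c3ccc(O[Si](C)(C)C(C)(C)C)c(O[Si](C)(C)C(C)(C)C)c3OC)[C@H]12 | intermediate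
17 | (1R,2R)-1-[3,4-bis(TBSO)-2-methoxyphenyl]-6,7-bis(TBSO)-8-methoxy-2,3-bis[4-(TBSO)benzoyl]-1,2-dihydronaphthalene (H-1 and H-2 cis) | COc1c([C@@H]2c3c(cc(O[Si](C)(C)C(C)(C)C)c(O[Si](C)(C)C(C)(C)C)c3OC)C=C(C(=O)c3ccc(O[Si](C)(C)C(C)(C)C)cc3)[C@@H]2C(=O)c2ccc(O[Si](C)(C)C(C)(C)C)cc2)ccc(O[Si](C)(C)C(C)(C)C)c1O[Si](C)(C)C(C)(C)C | intermediate
18 | (1R,2R)-1-(3,4-dihydroxy-2-methoxyphenyl)-6,7-dihydroxy-8-methoxy-2,3-bis(4-hydroxybenzoyl)-1,2-dihydronaphthalene | COc1c([C@@H]2c3c(cc(O)c(O)c3OC)C=C(C(=O)c3ccc(O)cc3)[C@@H]2C(=O)c2ccc(O)cc2)ccc(O)c1O | target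

Total step count: 14. Longest linear sequence: 8 steps (steps 1, 2, 3, 5, 6, 12, 13, 14, or equally steps 7 to 14).

Steps most likely to fail, in this order: step 13, step 12, step 14.

Step 13 bears the label and comes first. The chelate may discriminate the two helices of 15 poorly, unbound 15 may absorb and close without control, the pendant ring may close in place of ring A, or the benzylidene double bond may isomerise before closure, so that enantiomeric purity, constitution or the cis arrangement is eroded. The fallback uses known chemistry, sets out from 15 and comes back at 17. Direct irradiation of 15 without Lewis acid (366 nm, degassed toluene, 0 to 20 °C), the photocyclisation and [1,5]-H shift known for (E,E)-bis(benzylidene)succinic derivatives, should proceed through 16 and its mirror image, the (1R,8aR)-1,8a-dihydronaphthalene F1, and give 17 together with its (1S,2S) antipode F2. Preparative chromatography on a chiral stationary phase (amylose tris(3,5-dimethylphenylcarbamate)) then separates 17 from F2.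

In step 12, transfer of the hindered α-keto vinyl group from tin to palladium may be too slow, so that protodestannylation and homocoupling consume the partners. The fallback sets out from 8 (with 1 and 13) and comes back at 15. Compound 1 is silylated (TBSCl, iPr2NEt, CH2Cl2) to 2-bromo-1-[4-(TBSO)phenyl]ethan-1-one F3. Stille coupling of 8 with F3 at its unhindered sp3 carbon (Pd2(dba)3, tri(2-furyl)phosphine, THF, 60 °C) should give the mono-arylidene diketone (E)-2-[3,4-bis(TBSO)-5-methoxybenzylidene]-1,4-bis[4-(TBSO)phenyl]butane-1,4-dione F4. Its lithium enolate (LiN(iPr)2, THF, −78 °C) adds to aldehyde 13 to give the aldol F5 as a mixture of diastereomers, which is dehydrated (MsCl, Et3N; then DBU) to 15. The second arylidene bond is thus made by aldol condensation, with the alkene geometry under thermodynamic control.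

In step 14, the two liberated catechol units may be oxidised by air during isolation, and the cis ketone may epimerise at C-2 to the more stable trans isomer if the medium turns basic. The fallback sets out from 17 and comes back at 18. Desilylation with HF·pyridine is followed in the same flask by acetylation (Ac2O, pyridine, 0 °C) to the hexaacetate F6, which can be purified and stored without risk. Neutral deacetylation (NH4OAc, MeOH/H2O, 20 °C, argon) then releases 18 with volatile by-products only, so that the free hexaphenol needs no chromatography.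

Further compounds
F1 | step 13 | (1R,8aR)-1-[3,4-bis(TBSO)-2-methoxyphenyl]-6,7-bis(TBSO)-8-methoxy-2,3-bis[4-(TBSO)benzoyl]-1,8a-dihydronaphthalene (mirror image of 16) | COC1=C(O[Si](C)(C)C(C)(C)C)C(O[Si](C)(C)C(C)(C)C)=CC2=CC(C(=O)c3ccc(O[Si](C)(C)C(C)(C)C)cc3)=C(C(=O)c3ccc(O[Si](C)(C)C(C)(C)C)cc3)[C@@H](c3ccc(O[Si](C)(C)C(C)(C)C)c(O[Si](C)(C)C(C)(C)C)c3OC)[C@@H]12
F2 | step 13 | (1S,2S)-1-[3,4-bis(TBSO)-2-methoxyphenyl]-6,7-bis(TBSO)-8-methoxy-2,3-bis[4-(TBSO)benzoyl]-1,2-dihydronaphthalene (antipode of 17) | COc1c([C@H]2c3c(cc(O[Si](C)(C)C(C)(C)C)c(O[Si](C)(C)C(C)(C)C)c3OC)C=C(C(=O)c3ccc(O[Si](C)(C)C(C)(C)C)cc3)[C@H]2C(=O)c2ccc(O[Si](C)(C)C(C)(C)C)cc2)ccc(O[Si](C)(C)C(C)(C)C)c1O[Si](C)(C)C(C)(C)C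
F3 | step 12 | 2-bromo-1-[4-(TBSO)phenyl]ethan-1-one | O=C(CBr)c1ccc(O[Si](C)(C)C(C)(C)C)cc1
F4 | step 12 | (E)-2-[3,4-bis(TBSO)-5-methoxybenzylidene]-1,4-bis[4-(TBSO)phenyl]butane-1,4-dione | O=C(c1ccc(O[Si](C)(C)C(C)(C)C)cc1)/C(=C/c1cc(OC)c(O[Si](C)(C)C(C)(C)C)c(O[Si](C)(C)C(C)(C)C)c1)CC(=O)c1ccc(O[Si](C)(C)C(C)(C)C)cc1
F5 | step 12 | (E)-2-[3,4-bis(TBSO)-5-methoxybenzylidene]-3-[[3,4-bis(TBSO)-2-methoxyphenyl](hydroxy)methyl]-1,4-bis[4-(TBSO)phenyl]butane-1,4-dione (mixture of diastereomers) | O=C(c1ccc(O[Si](C)(C)C(C)(C)C)cc1)/C(=C/c1cc(OC)c(O[Si](C)(C)C(C)(C)C)c(O[Si](C)(C)C(C)(C)C)c1)C(C(O)c1ccc(O[Si](C)(C)C(C)(C)C)c(O[Si](C)(C)C(C)(C)C)c1OC)C(=O)c1ccc(O[Si](C)(C)C(C)(C)C)cc1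
F6 | step 14 | (1R,2R)-1-(3,4-diacetoxy-2-methoxyphenyl)-6,7-diacetoxy-8-methoxy-2,3-bis(4-acetoxybenzoyl)-1,2-dihydronaphthalene | COc1c([C@@H]2c3c(cc(OC(C)=O)c(OC(C)=O)c3OC)C=C(C(=O)c3ccc(OC(C)=O)cc3)[C@@H]2C(=O)c2ccc(OC(C)=O)cc2)ccc(OC(C)=O)c1OC(C)=O
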